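The ansa ring is opened at the C1–N anilide bond and at C2=C3. This isolates the hard part, the syn C6-methyl/C7-oxygen pair beside the Z C4=C5 alkene. Tying the C7 oxygen to C3 folds these atoms into one six-membered ring (O, C3, C4, C5, C6, C7), a cis-5,6-disubstituted 5,6-dihydropyran-2-one. A single catalytic asymmetric hetero-Diels–Alder reaction joins enal 15, the complete C7–C21 fragment (nitroarene, C15 silyl ether, no free O–H or N–H), to ketene-acetal diene 18. It forms C6–C7 and O–C3, sets both stereocentres and locks the alkene cis. Lactol opening by a Wittig reaction, then macrolactamisation, complete the target.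

Key step: step 11

Remark (numbering and abbreviations): C1 = lactam carbonyl, C2–C15 = ansa chain, C16–C21 = carbocycle, N on C20. Ar = 2,5-dimethoxy-3-nitrophenyl; TBS = tert-butyldimethylsilyl; pin = pinacolato; (R)-TRIP = (R)-3,3'-bis(2,4,6-triisopropylphenyl)-1,1'-binaphthyl-2,2'-diyl hydrogen phosphate; BOP-Cl = bis(2-oxo-3-oxazolidinyl)phosphinic chloride.

Assumption: the (R)-phosphoric acid and the (R)-BINOL complex of tetravalent titanium are taken to open the Re face of the bound aldehyde, as is usual for aryl and alkenyl aldehydes. If a trial shows the opposite sense, the mirror-image catalyst is used and nothing else changes.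

Step 1
Reactants: 1 2-hydroxy-5-methoxy-3-nitrobenzaldehyde
Product: 2 2,5-dimethoxy-3-nitrobenzaldehyde
Conditions: MeI, K2CO3, DMF, 50 °C
Reagents that add atoms: iodomethane, CI
Why: Williamson O-methylation: the ortho-nitrophenol is acidic enough for K2CO3 and its phenoxide is the only nucleophile present, so the aldehyde and the nitro group stay untouched.

Step 2
Reactants: 2 2,5-dimethoxy-3-nitrobenzaldehyde; 3 (Z)-crotylboronic acid pinacol ester
Product: 5 (1R,2S)-1-Ar-2-methylbut-3-en-1-ol, via boryl ether 4 (not isolated)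
Conditions: (R)-TRIP (5 mol %), PhMe, −30 °C; aq. NaHCO3
Reagents that add atoms: none
Why: Brønsted-acid-catalysed asymmetric crotylboration through a closed chair (Zimmerman–Traxler) transition state: the Z-boronate geometry is translated into the 14,15-syn pair and the (R)-acid should direct attack to the Re face of 2, giving 15R and 14S, while the boron reagent leaves the nitro group alone.

Step 3
Reactants: 5 (1R,2S)-1-Ar-2-methylbut-3-en-1-ol
Product: 6 (1R,2S)-1-Ar-1-(TBSO)-2-methylbut-3-ene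
Conditions: TBSOTf, 2,6-lutidine, CH2Cl2, 0 °C
Reagents that add atoms: tert-butyldimethylsilyl trifluoromethanesulfonate, CC(C)(C)[Si](C)(C)OS(=O)(=O)C(F)(F)F
Why: Silyl triflate silylation, strong enough for the hindered benzylic alcohol, masks O15 for every later step up to the last one without touching C15.

Step 4
Reactants: 6 (1R,2S)-1-Ar-1-(TBSO)-2-methylbut-3-ene
Product: 7 (4S,5R)-5-Ar-5-(TBSO)-4-methylpentanal
Conditions: Rh(acac)(CO)2 (2 mol %), Xantphos (4 mol %), CO/H2 (1:1, 20 bar), PhMe, 70 °C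
Reagents that add atoms: carbon monoxide, [C-]#[O+]
Why: Rhodium-catalysed linear-selective hydroformylation: the wide-bite-angle diphosphine and the branching at C14 should steer the formyl group to the terminal carbon, so that C11 is added in one step without organometallic reagents that would attack the nitroarene.

Step 5
Reactants: 7 (4S,5R)-5-Ar-5-(TBSO)-4-methylpentanal
Product: 8 (2S,4S,5R)-5-Ar-5-(TBSO)-4-methyl-1-oxopentan-2-yl benzoate
Conditions: (S)-α,α-diphenylprolinol trimethylsilyl ether (20 mol %), (PhCO2)2, THF, 0 °C to rt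
Reagents that add atoms: dibenzoyl peroxide, O=C(OOC(=O)c1ccccc1)c1ccccc1
Why: Enamine-catalysed α-benzoyloxylation of an α-unbranched aldehyde: the bulky (S)-pyrrolidine shields one face of the E-enamine, so the peroxide oxygen should arrive from the open face and set 12S under catalyst control, and the α-acyloxy aldehyde is stable enough to be isolated.

Step 6
Reactants: 8 (2S,4S,5R)-5-Ar-5-(TBSO)-4-methyl-1-oxopentan-2-yl benzoate; 3 (Z)-crotylboronic acid pinacol ester
Product: 10 (3S,4R,5S,7S,8R)-8-Ar-8-(TBSO)-3,7-dimethyloct-1-ene-4,5-diol, via boryl ether benzoate 9 (not isolated)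
Conditions: (R)-TRIP (5 mol %), PhMe, −30 to 0 °C; then K2CO3 (cat.), MeOH, rt
Reagents that add atoms: none
Why: Second asymmetric Z-crotylboration followed by methanolysis: the chair transition state gives the 10,11-syn pair, and the dipole-minimised (Cornforth-type) conformer of the α-acyloxy aldehyde and the (R)-acid both favour the Re face, so 11R should form anti to O12 in a matched case before K2CO3/MeOH strips borate and benzoate.

Step 7
Reactants: 10 (3S,4R,5S,7S,8R)-8-Ar-8-(TBSO)-3,7-dimethyloct-1-ene-4,5-diol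
Product: 11 (3S,4R,5S,7S,8R)-8-Ar-8-(TBSO)-4,5-dimethoxy-3,7-dimethyloct-1-ene
Conditions: Me3OBF4, 1,8-bis(dimethylamino)naphthalene, 4 Å MS, CH2Cl2, rt
Reagents that add atoms: trimethyloxonium tetrafluoroborate, C[O+](C)C.F[B-](F)(F)F
Why: Double O-methylation with a Meerwein salt and a non-nucleophilic proton scavenger converts both hydroxyls at once and generates no alkoxide, which rules out silyl migration from O15 and side reactions of the nitroarene.

Step 8
Reactants: 11 (3S,4R,5S,7S,8R)-8-Ar-8-(TBSO)-4,5-dimethoxy-3,7-dimethyloct-1-ene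
Product: 13 (2R,3R,4S,6S,7R)-7-Ar-7-(TBSO)-3,4-dimethoxy-2,6-dimethylheptanal, via secondary ozonide 12 (not isolated)
Conditions: O3, CH2Cl2, −78 °C; then PPh3, −78 °C to rt
Reagents that add atoms: ozone, [O-][O+]=O
Why: Ozonolysis with reductive work-up cleaves the only alkene, the nitro-deactivated arene reacting far more slowly, and the neutral conditions should keep the new α-centre C10 intact.

Step 9
Reactants: 13 (2R,3R,4S,6S,7R)-7-Ar-7-(TBSO)-3,4-dimethoxy-2,6-dimethylheptanal; 14 2-(triphenylphosphoranylidene)propanal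
Product: 15 (2E,4S,5R,6S,8S,9R)-9-Ar-9-(TBSO)-5,6-dimethoxy-2,4,8-trimethylnon-2-enal
Conditions: PhMe, 90 °C
Reagents that add atoms: none
Why: Wittig olefination with a stabilised formyl ylide, which is E-selective for trisubstituted enals, installs C7, C8 and the C8 methyl group in one step under neutral conditions, and the hindered α-methyl enal formed should not react a second time.

Step 10
Reactants: 16 methyl (E)-pent-3-enoate
Product: 18 (1E,3E)-1-methoxy-1-(trimethylsilyloxy)penta-1,3-diene, via lithium dienolate 17 (not isolated)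
Conditions: LiN(iPr)2 (commercial solution), THF, −78 °C; then Me3SiCl, −78 °C to rt; non-aqueous work-up, distillation
Reagents that add atoms: chlorotrimethylsilane, C[Si](C)(C)Cl
Why: Kinetic α-deprotonation of the β,γ-unsaturated ester followed by O-silylation (silyl ketene acetal formation) leaves the E C3=C4 bond untouched, which γ-deprotonation of the conjugated isomer would not guarantee.

Step 11
Reactants: 15 (2E,4S,5R,6S,8S,9R)-9-Ar-9-(TBSO)-5,6-dimethoxy-2,4,8-trimethylnon-2-enal; 18 (1E,3E)-1-methoxy-1-(trimethylsilyloxy)penta-1,3-diene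
Product: 20 (5S,6R)-5-methyl-6-[(2E,4S,5R,6S,8S,9R)-9-Ar-9-(TBSO)-5,6-dimethoxy-4,8-dimethylnon-2-en-2-yl]-5,6-dihydro-2H-pyran-2-one, via cyclic orthoester 19 (not isolated)
Conditions: Ti(OiPr)4 (20 mol %), (R)-BINOL (40 mol %), 4 Å MS, 18 (2.5 equiv), PhMe, −20 °C; then CF3CO2H (cat.), wet CH2Cl2, 0 °C
Reagents that add atoms: none
Why: The (R)-binaphtholate complex of tetravalent titanium binds the C7 carbonyl oxygen anti to C8, and the s-cis ketene acetal 18 then bonds through its methyl-bearing terminus to C7 and through its acetal carbon to the carbonyl oxygen, either in one asynchronous [4+2] event or stepwise as a γ-selective vinylogous Mukaiyama aldol addition; acid finally collapses orthoester 19 (or the Z-hydroxy ester of the stepwise path) to lactone 20. The closest known reaction type is the Lewis-acid-catalysed asymmetric hetero-Diels–Alder reaction, or vinylogous aldol–lactonisation, of 1-alkoxy-1-silyloxy dienes with aryl and alkenyl aldehydes. The single new ring (O, C3, C4, C5, C6, C7) closes as a [4+2] cycloaddition on the concerted path and as a 6-exo-trig acyl substitution by the C7 oxygen on the stepwise path, and on both the ring forces C4=C5 to be cis. C7 (R) is set by the catalyst, whose (R)-ligand should leave the Re face of the aldehyde open, the nearest substrate centre C10 being too far away to interfere; C6 (S) is set relative to C7 by the endo placement of the C8 alkenyl residue over the diene, which puts it cis to the outward-pointing methyl group of the 3E alkene. The step needs 1,2- over 1,4-addition, γ- over α-attack and reaction through the s-cis diene; the α-methyl group and the branched C10 of 15 block the β-carbon, the bulky catalyst-bound aldehyde disfavours the hindered α-carbon of the diene, and the absence of any O–H or N–H in 15 keeps the catalyst alive.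

Step 12
Reactants: 20 lactone (5S,6R)-5-methyl-6-alkenyl-5,6-dihydro-2H-pyran-2-one
Product: 22 the corresponding (5S,6R)-5,6-dihydro-2H-pyran-2-ol (lactol as anomer mixture), via aluminium lactolate 21 (not isolated)
Conditions: i-Bu2AlH (1.2 equiv), CH2Cl2, −78 °C; then aq. potassium sodium tartrate
Reagents that add atoms: none
Why: Partial lactone reduction with i-Bu2AlH: at −78 °C the tetrahedral aluminium lactolate persists until work-up, hydride adds 1,2, and the nitro group, silyl ether and stereocentres are left alone.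

Step 13
Reactants: 22 lactol; 23 methyl 2-(triphenylphosphoranylidene)propanoate
Product: 25 methyl (2E,4Z,6S,7R,8E,10S,11R,12S,14S,15R)-15-Ar-15-(TBSO)-7-hydroxy-11,12-dimethoxy-2,6,8,10,14-pentamethylpentadeca-2,4,8-trienoate, via open-chain hydroxy enal 24 (not isolated)
Conditions: PhMe, 70 °C
Reagents that add atoms: none
Why: Wittig olefination of a lactol through its ring-opened tautomer: the stabilised α-methyl ylide should give the E C2=C3 bond, C4=C5 keeps the cis geometry it had in the ring, O7 is set free, and the salt-free neutral medium minimises enal isomerisation, C6 epimerisation and oxa-Michael reclosure.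

Step 14
Reactants: 25 hydroxy trienoate
Product: 27 the 7-O-carbamoyl derivative of 25 (7-OC(O)NH2), via N-trichloroacetyl carbamate 26 (not isolated)
Conditions: Cl3CC(O)NCO, CH2Cl2, 0 °C; then K2CO3 (cat.), MeOH, rt
Reagents that add atoms: trichloroacetyl isocyanate, O=C=NC(=O)C(Cl)(Cl)Cl
Why: Carbamoylation by addition of the alcohol to an acyl isocyanate and methanolysis of the trichloroacetyl group; O7–H is the only nucleophile because nitrogen is still stored as the nitro group, and C7 is not touched.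

Step 15
Reactants: 27 carbamate nitro ester
Product: 28 the corresponding aniline (3-amino-2,5-dimethoxyphenyl in place of Ar)
Conditions: Zn dust, AcOH/THF, 0 °C to rt
Reagents that add atoms: none
Why: Dissolving-metal (zinc/acetic acid) reduction of the nitroarene to the aniline, a method that spares the triene, the ester, the allylic carbamate and the silyl ether, unlike catalytic hydrogenation.

Step 16
Reactants: 28 amino ester
Product: 30 seco amino acid (C1 carboxylic acid and C20 NH2), via lithium carboxylate 29 (not isolated)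
Conditions: LiOH, THF/MeOH/H2O, rt; then 1 M HCl to pH 5
Reagents that add atoms: lithium hydroxide, [Li+].[OH-]
Why: Saponification: the methyl ester is far more electrophilic than the primary carbamate, and after step 15 the arene is no longer activated towards hydroxide, so only C1 should react.

Step 17
Reactants: 30 seco amino acid
Product: 32 19-membered macrolactam (hydroquinone 18,21-dimethyl ether with 15-OTBS and 7-OC(O)NH2), via mixed phosphinic anhydride 31 (not isolated)
Conditions: BOP-Cl, iPr2NEt, PhMe (1 mM, slow addition), 85 °C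
Reagents that add atoms: none
Why: Macrolactamisation through a mixed carboxylic–phosphinic anhydride under high dilution closes the 19-membered ring at C1–N; the aniline is the only competent nucleophile because O7 and O15 are blocked.

Step 18
Reactants: 32 macrolactam
Product: 33 15-O-TBS benzoquinone macrolactam
Conditions: (NH4)2Ce(NO3)6, MeCN/H2O, 0 °C
Reagents that add atoms: water, O
Why: Oxidative demethylation of the para-dimethoxyarene with tetravalent cerium gives the 1,4-benzoquinone (C18 and C21 carbonyls), the electron-rich anilide ring being oxidised much faster than the alkenes, and the silyl ether shields the benzylic C15 position.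

Step 19
Reactants: 33 15-O-TBS benzoquinone macrolactam
Product: 34 target CNP0557283.1 (6S,7R,10S,11R,12S,14S,15R; 2E,4Z,8E)
Conditions: HF·pyridine, THF, 0 °C to rt
Reagents that add atoms: none
Why: Fluoride-induced desilylation under mildly acidic conditions, chosen because the quinone and the carbamate are base-sensitive, releases O15–H without touching C15.

Compound list
1 | 2-hydroxy-5-methoxy-3-nitrobenzaldehyde | O=Cc1cc(OC)cc([N+](=O)[O-])c1O | starting material
2 | 2,5-dimethoxy-3-nitrobenzaldehyde | O=Cc1cc(OC)cc([N+](=O)[O-])c1OC | intermediate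
3 | (Z)-crotylboronic acid pinacol ester | C/C=C\CB1OC(C)(C)C(C)(C)O1 | starting material
4 | O-(pinacolatoboryl) ether of 5 | C=C[C@H](C)[C@@H](OB2OC(C)(C)C(C)(C)O2)c1cc(OC)cc([N+](=O)[O-])c1OC | intermediate
5 | (1R,2S)-1-Ar-2-methylbut-3-en-1-ol | C=C[C@H](C)[C@@H](O)c1cc(OC)cc([N+](=O)[O-])c1OC | intermediate
6 | (1R,2S)-1-Ar-1-(TBSO)-2-methylbut-3-ene | C=C[C@H](C)[C@@H](O[Si](C)(C)C(C)(C)C)c1cc(OC)cc([N+](=O)[O-])c1OC | intermediate
7 | (4S,5R)-5-Ar-5-(TBSO)-4-methylpentanal | O=CCC[C@H](C)[C@@H](O[Si](C)(C)C(C)(C)C)c1cc(OC)cc([N+](=O)[O-])c1OC | intermediate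
8 | (2S,4S,5R)-5-Ar-5-(TBSO)-4-methyl-1-oxopentan-2-yl benzoate | O=C[C@@H](OC(=O)c2ccccc2)C[C@H](C)[C@@H](O[Si](C)(C)C(C)(C)C)c1cc(OC)cc([N+](=O)[O-])c1OC | intermediate
9 | (3S,4R,5S,7S,8R)-8-Ar-8-(TBSO)-3,7-dimethyl-4-(pinacolatoboryloxy)oct-1-en-5-yl benzoate | C=C[C@H](C)[C@@H](OB2OC(C)(C)C(C)(C)O2)[C@@H](OC(=O)c3ccccc3)C[C@H](C)[C@@H](O[Si](C)(C)C(C)(C)C)c1cc(OC)cc([N+](=O)[O-])c1OC | intermediate
10 | (3S,4R,5S,7S,8R)-8-Ar-8-(TBSO)-3,7-dimethyloct-1-ene-4,5-diol | C=C[C@H](C)[C@@H](O)[C@@H](O)C[C@H](C)[C@@H](O[Si](C)(C)C(C)(C)C)c1cc(OC)cc([N+](=O)[O-])c1OC | intermediate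
11 | (3S,4R,5S,7S,8R)-8-Ar-8-(TBSO)-4,5-dimethoxy-3,7-dimethyloct-1-ene | C=C[C@H](C)[C@@H](OC)[C@@H](OC)C[C@H](C)[C@@H](O[Si](C)(C)C(C)(C)C)c1cc(OC)cc([N+](=O)[O-])c1OC | intermediate
12 | secondary ozonide of 11 (3-substituted 1,2,4-trioxolane, ring carbon unassigned) | C2OC(OO2)[C@H](C)[C@@H](OC)[C@@H](OC)C[C@H](C)[C@@H](O[Si](C)(C)C(C)(C)C)c1cc(OC)cc([N+](=O)[O-])c1OC | intermediate
13 | (2R,3R,4S,6S,7R)-7-Ar-7-(TBSO)-3,4-dimethoxy-2,6-dimethylheptanal | O=C[C@H](C)[C@@H](OC)[C@@H](OC)C[C@H](C)[C@@H](O[Si](C)(C)C(C)(C)C)c1cc(OC)cc([N+](=O)[O-])c1OC | intermediate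
14 | 2-(triphenylphosphoranylidene)propanal | CC(C=O)=P(c1ccccc1)(c1ccccc1)c1ccccc1 | starting material
15 | (2E,4S,5R,6S,8S,9R)-9-Ar-9-(TBSO)-5,6-dimethoxy-2,4,8-trimethylnon-2-enal (C7–C21 enal) | O=C/C(C)=C/[C@H](C)[C@@H](OC)[C@@H](OC)C[C@H](C)[C@@H](O[Si](C)(C)C(C)(C)C)c1cc(OC)cc([N+](=O)[O-])c1OC | intermediate
16 | methyl (E)-pent-3-enoate | C/C=C/CC(=O)OC | starting material
17 | lithium (1Z,3E)-1-methoxypenta-1,3-dien-1-olate | C/C=C/C=C(\OC)[O-].[Li+] | intermediate
18 | (1E,3E)-1-methoxy-1-(trimethylsilyloxy)penta-1,3-diene | C/C=C/C=C(\OC)O[Si](C)(C)C | intermediate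
19 | cycloadduct, (5S,6R)-2-methoxy-2-(trimethylsilyloxy)-5-methyl-6-alkenyl-5,6-dihydro-2H-pyran (C3 unassigned) | COC2(O[Si](C)(C)C)C=C[C@H](C)[C@@H](O2)/C(C)=C/[C@H](C)[C@@H](OC)[C@@H](OC)C[C@H](C)[C@@H](O[Si](C)(C)C(C)(C)C)c1cc(OC)cc([N+](=O)[O-])c1OC | intermediate
20 | (5S,6R)-5-methyl-6-[(2E,4S,5R,6S,8S,9R)-9-Ar-9-(TBSO)-5,6-dimethoxy-4,8-dimethylnon-2-en-2-yl]-5,6-dihydro-2H-pyran-2-one (cis lactone) | O=C2C=C[C@H](C)[C@@H](O2)/C(C)=C/[C@H](C)[C@@H](OC)[C@@H](OC)C[C@H](C)[C@@H](O[Si](C)(C)C(C)(C)C)c1cc(OC)cc([N+](=O)[O-])c1OC | intermediate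
21 | diisobutylaluminium lactolate of 22 | CC(C)C[Al](CC(C)C)OC2C=C[C@H](C)[C@@H](O2)/C(C)=C/[C@H](C)[C@@H](OC)[C@@H](OC)C[C@H](C)[C@@H](O[Si](C)(C)C(C)(C)C)c1cc(OC)cc([N+](=O)[O-])c1OC | intermediate
22 | lactol, (5S,6R)-5-methyl-6-alkenyl-5,6-dihydro-2H-pyran-2-ol (anomer mixture) | OC2C=C[C@H](C)[C@@H](O2)/C(C)=C/[C@H](C)[C@@H](OC)[C@@H](OC)C[C@H](C)[C@@H](O[Si](C)(C)C(C)(C)C)c1cc(OC)cc([N+](=O)[O-])c1OC | intermediate
23 | methyl 2-(triphenylphosphoranylidene)propanoate | COC(=O)C(C)=P(c1ccccc1)(c1ccccc1)c1ccccc1 | starting material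
24 | open-chain tautomer of 22, (4Z,6S,7R)-7-hydroxy C3 enal | O=C/C=C\[C@H](C)[C@@H](O)/C(C)=C/[C@H](C)[C@@H](OC)[C@@H](OC)C[C@H](C)[C@@H](O[Si](C)(C)C(C)(C)C)c1cc(OC)cc([N+](=O)[O-])c1OC | intermediate
25 | methyl (2E,4Z,6S,7R,8E,10S,11R,12S,14S,15R)-15-Ar-15-(TBSO)-7-hydroxy-11,12-dimethoxy-2,6,8,10,14-pentamethylpentadeca-2,4,8-trienoate | COC(=O)/C(C)=C/C=C\[C@H](C)[C@@H](O)/C(C)=C/[C@H](C)[C@@H](OC)[C@@H](OC)C[C@H](C)[C@@H](O[Si](C)(C)C(C)(C)C)c1cc(OC)cc([N+](=O)[O-])c1OC | intermediate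
26 | 7-O-(N-trichloroacetylcarbamoyl) derivative of 25 | COC(=O)/C(C)=C/C=C\[C@H](C)[C@@H](OC(=O)NC(=O)C(Cl)(Cl)Cl)/C(C)=C/[C@H](C)[C@@H](OC)[C@@H](OC)C[C@H](C)[C@@H](O[Si](C)(C)C(C)(C)C)c1cc(OC)cc([N+](=O)[O-])c1OC | intermediate
27 | 7-O-carbamoyl derivative of 25 | COC(=O)/C(C)=C/C=C\[C@H](C)[C@@H](OC(N)=O)/C(C)=C/[C@H](C)[C@@H](OC)[C@@H](OC)C[C@H](C)[C@@H](O[Si](C)(C)C(C)(C)C)c1cc(OC)cc([N+](=O)[O-])c1OC | intermediate
28 | amino ester (27 with 3-amino-2,5-dimethoxyphenyl) | COC(=O)/C(C)=C/C=C\[C@H](C)[C@@H](OC(N)=O)/C(C)=C/[C@H](C)[C@@H](OC)[C@@H](OC)C[C@H](C)[C@@H](O[Si](C)(C)C(C)(C)C)c1cc(OC)cc(N)c1OC | intermediate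
29 | lithium carboxylate of 30 | [Li+].[O-]C(=O)/C(C)=C/C=C\[C@H](C)[C@@H](OC(N)=O)/C(C)=C/[C@H](C)[C@@H](OC)[C@@H](OC)C[C@H](C)[C@@H](O[Si](C)(C)C(C)(C)C)c1cc(OC)cc(N)c1OC | intermediate
30 | seco amino acid (2E,4Z,6S,7R,8E,10S,11R,12S,14S,15R) | OC(=O)/C(C)=C/C=C\[C@H](C)[C@@H](OC(N)=O)/C(C)=C/[C@H](C)[C@@H](OC)[C@@H](OC)C[C@H](C)[C@@H](O[Si](C)(C)C(C)(C)C)c1cc(OC)cc(N)c1OC | intermediate
31 | mixed anhydride of 30 with bis(2-oxo-3-oxazolidinyl)phosphinic acid | O=C2OCCN2P(=O)(N3CCOC3=O)OC(=O)/C(C)=C/C=C\[C@H](C)[C@@H](OC(N)=O)/C(C)=C/[C@H](C)[C@@H](OC)[C@@H](OC)C[C@H](C)[C@@H](O[Si](C)(C)C(C)(C)C)c1cc(OC)cc(N)c1OC | intermediate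
32 | 19-membered macrolactam, 18,21-di-O-methyl hydroquinone, 15-OTBS, 7-OC(O)NH2 | CO[C@H]1[C@@H](OC)C[C@H](C)[C@@H](O[Si](C)(C)C(C)(C)C)c2cc(OC)cc(NC(=O)/C(C)=C/C=C\[C@H](C)[C@@H](OC(N)=O)/C(C)=C/[C@@H]1C)c2OC | intermediate
33 | 15-O-TBS benzoquinone macrolactam | CO[C@H]1[C@@H](OC)C[C@H](C)[C@@H](O[Si](C)(C)C(C)(C)C)C2=CC(=O)C=C(NC(=O)/C(C)=C/C=C\[C@H](C)[C@@H](OC(N)=O)/C(C)=C/[C@@H]1C)C2=O | intermediate
34 | CNP0557283.1 | CO[C@H]1[C@@H](OC)C[C@H](C)[C@@H](O)C2=CC(=O)C=C(NC(=O)/C(C)=C/C=C\[C@H](C)[C@@H](OC(N)=O)/C(C)=C/[C@@H]1C)C2=O | target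

Total step count: 19. Longest linear sequence: 18 steps (steps 1–9 and 11–19). Step 10 is the only branch.

Steps most likely to fail

1. Step 11.
- Risk: the dienolate may react through its s-trans conformer, which leads to an open-chain E-enoate that cannot lactonise. It may also attack through its α-carbon. Endo/exo or facial discrimination may be weak, and turnover with the hindered α-methyl enal may be slow.
- Fallback: it sets out from 15 and comes back at 20. C6–C7 is made by a third Z-crotylboration and the same ring is closed at C4=C5 by metathesis.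
- Enal 15 and boronate 3 with (R)-TRIP in PhMe should give the C7 boryl ether F1.
- Aqueous work-up hydrolyses this to the (6S,7R)-syn homoallylic alcohol F2.
- Acryloyl chloride and iPr2NEt in CH2Cl2 give the acrylate F3.
- The second-generation Grubbs catalyst in refluxing CH2Cl2 closes F3 to lactone 20; the trisubstituted C8=C9 alkene is too hindered to take part.

2. Step 13.
- Risk: Z-to-E isomerisation of the transient hydroxy enal, vinylogous enolisation at C6, sluggish ring opening of the lactol, or oxa-Michael reclosure of O7 onto C3.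
- Fallback: it sets out from 20 and comes back at 27. O7 is blocked before the aldehyde is released.
- AlMe3/MeONHMe·HCl (CH2Cl2, 0 °C) opens the lactone to the (Z)-hydroxy Weinreb amide F4.
- Cl3CC(O)NCO gives the N-trichloroacetyl carbamate F5, and K2CO3/MeOH converts it into the carbamate amide F6.
- i-Bu2AlH (THF, −78 °C, hydrolytic work-up) gives the (Z)-enal carbamate F7, which can no longer cyclise.
- F7 is treated with ylide 23 at room temperature to give 27.

3. Step 5.
- Risk: deactivation of the amine catalyst by the peroxide, incomplete conversion, or erosion of the new C12 centre by enolisation during isolation.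
- Fallback: it sets out from 7 and comes back at 10. The oxygen is stored in a configurationally stable 1,2-diol instead of an α-acyloxy aldehyde.
- An O-selective nitroso aldol reaction of 7 with nitrosobenzene and D-proline gives the (12S)-α-anilinoxy aldehyde F8.
- NaBH4 reduces this in the same pot to the anilinoxy alcohol F9.
- CuSO4 in MeOH cleaves the N–O bond to give the 1,2-diol F10.
- Et3SiCl/imidazole gives the bis(triethylsilyl) ether F11.
- Swern conditions oxidise only the primary silyl ether, giving the α-silyloxy aldehyde F12.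
- Crotylboration with 3 as in step 6 gives the boryl ether F13 and, after hydrolysis, the alcohol F14.
- Pyridinium p-toluenesulfonate in MeOH removes the triethylsilyl group of F14 to give 10; the TBS ether stays.

Further compounds
F1 | step 11 | C7 O-(pinacolatoboryl) ether of F2 | C=C[C@H](C)[C@@H](OB2OC(C)(C)C(C)(C)O2)/C(C)=C/[C@H](C)[C@@H](OC)[C@@H](OC)C[C@H](C)[C@@H](O[Si](C)(C)C(C)(C)C)c1cc(OC)cc([N+](=O)[O-])c1OC
F2 | step 11 | (3S,4R,5E,7S,8R,9S,11S,12R)-12-Ar-12-(TBSO)-8,9-dimethoxy-3,5,7,11-tetramethyldodeca-1,5-dien-4-ol | C=C[C@H](C)[C@@H](O)/C(C)=C/[C@H](C)[C@@H](OC)[C@@H](OC)C[C@H](C)[C@@H](O[Si](C)(C)C(C)(C)C)c1cc(OC)cc([N+](=O)[O-])c1OC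
F3 | step 11 | acrylate ester of F2 | C=C[C@H](C)[C@@H](OC(=O)C=C)/C(C)=C/[C@H](C)[C@@H](OC)[C@@H](OC)C[C@H](C)[C@@H](O[Si](C)(C)C(C)(C)C)c1cc(OC)cc([N+](=O)[O-])c1OC
F4 | step 13 | (4Z,6S,7R)-7-hydroxy C3 N-methoxy-N-methylamide | CON(C)C(=O)/C=C\[C@H](C)[C@@H](O)/C(C)=C/[C@H](C)[C@@H](OC)[C@@H](OC)C[C@H](C)[C@@H](O[Si](C)(C)C(C)(C)C)c1cc(OC)cc([N+](=O)[O-])c1OC
F5 | step 13 | 7-O-(N-trichloroacetylcarbamoyl) derivative of F4 | CON(C)C(=O)/C=C\[C@H](C)[C@@H](OC(=O)NC(=O)C(Cl)(Cl)Cl)/C(C)=C/[C@H](C)[C@@H](OC)[C@@H](OC)C[C@H](C)[C@@H](O[Si](C)(C)C(C)(C)C)c1cc(OC)cc([N+](=O)[O-])c1OC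
F6 | step 13 | 7-O-carbamoyl derivative of F4 | CON(C)C(=O)/C=C\[C@H](C)[C@@H](OC(N)=O)/C(C)=C/[C@H](C)[C@@H](OC)[C@@H](OC)C[C@H](C)[C@@H](O[Si](C)(C)C(C)(C)C)c1cc(OC)cc([N+](=O)[O-])c1OC
F7 | step 13 | (4Z,6S,7R)-7-carbamoyloxy C3 enal | O=C/C=C\[C@H](C)[C@@H](OC(N)=O)/C(C)=C/[C@H](C)[C@@H](OC)[C@@H](OC)C[C@H](C)[C@@H](O[Si](C)(C)C(C)(C)C)c1cc(OC)cc([N+](=O)[O-])c1OC
F8 | step 5 | (2S,4S,5R)-2-(anilinooxy)-5-Ar-5-(TBSO)-4-methylpentanal | O=C[C@@H](ONc2ccccc2)C[C@H](C)[C@@H](O[Si](C)(C)C(C)(C)C)c1cc(OC)cc([N+](=O)[O-])c1OC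
F9 | step 5 | (2S,4S,5R)-2-(anilinooxy)-5-Ar-5-(TBSO)-4-methylpentan-1-ol | OC[C@@H](ONc2ccccc2)C[C@H](C)[C@@H](O[Si](C)(C)C(C)(C)C)c1cc(OC)cc([N+](=O)[O-])c1OC
F10 | step 5 | (2S,4S,5R)-5-Ar-5-(TBSO)-4-methylpentane-1,2-diol | OC[C@@H](O)C[C@H](C)[C@@H](O[Si](C)(C)C(C)(C)C)c1cc(OC)cc([N+](=O)[O-])c1OC
F11 | step 5 | 1,2-bis(triethylsilyl) ether of F10 | CC[Si](CC)(CC)OC[C@@H](O[Si](CC)(CC)CC)C[C@H](C)[C@@H](O[Si](C)(C)C(C)(C)C)c1cc(OC)cc([N+](=O)[O-])c1OC
F12 | step 5 | (2S,4S,5R)-5-Ar-5-(TBSO)-4-methyl-2-(triethylsilyloxy)pentanal | O=C[C@@H](O[Si](CC)(CC)CC)C[C@H](C)[C@@H](O[Si](C)(C)C(C)(C)C)c1cc(OC)cc([N+](=O)[O-])c1OC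
F13 | step 5 | C11 O-(pinacolatoboryl) ether of F14 | C=C[C@H](C)[C@@H](OB2OC(C)(C)C(C)(C)O2)[C@@H](O[Si](CC)(CC)CC)C[C@H](C)[C@@H](O[Si](C)(C)C(C)(C)C)c1cc(OC)cc([N+](=O)[O-])c1OC
F14 | step 5 | (3S,4R,5S,7S,8R)-8-Ar-8-(TBSO)-3,7-dimethyl-5-(triethylsilyloxy)oct-1-en-4-ol | C=C[C@H](C)[C@@H](O)[C@@H](O[Si](CC)(CC)CC)C[C@H](C)[C@@H](O[Si](C)(C)C(C)(C)C)c1cc(OC)cc([N+](=O)[O-])c1OC
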